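**Plan**

- Retrosynthesis (chroman-4-one numbering of the target): the carboxylic acid and the C5 hydroxyl are tied back as a six-membered aryl lactone (temporary ring). The cuts then follow in this order: C4–C3, O1–C2, C8–prenyl, C4a–C4 (formyl carbon), and the bond from C6 to the benzylic carbon of the side chain.
- Enabling feature: in the ring O1/C2/C3/C4/C4a/C8a the ketone carbon C4 is bonded to C3, which carries a methyl group and sits next to the O-bearing C2. The unit C4–C3(–CH3) is therefore the Markovnikov adduct of an aryl aldehyde C–H across the vinyl group of an aryl (R)-but-3-en-2-yl ether. Carbene umpolung of the formyl carbon joins it to an unactivated alkene carbon.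
- Forward order: the benzene ring is bought (3,5-dimethoxyphenol). The lactone ring comes from a Friedel–Crafts/hemiacetal cascade and oxidation. Formylation, chelation-controlled demethylation, O-tert-prenylation/Claisen rearrangement and Mitsunobu etherification follow. The carbene-catalysed hydroacylation closes the dihydropyranone as the last ring, and the lactone is then opened.
- Stereochemistry: the side-chain (R) center comes from the (S)-prolinol silyl ether catalyst. C2 (R) comes from commercial (S)-but-3-en-2-ol by Mitsunobu inversion. C3 (R) comes from C2 by substrate control and equilibration to the trans isomer.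

Key step: step 8

Remark: intermediates 3–16 are numbered as chromans with the lactone oxygen as O1; in 18 the positions C8, C9 and C10 correspond to C2, C3 and C4 of the target.

**Route**

Step 1
Reactants: 1 3,5-dimethoxyphenol; 2 (E)-oct-2-enal
Product: 4 (R)-5,7-dimethoxy-4-pentylchroman-2-one, via lactol 3 (not isolated)
Conditions: (i) (S)-2-[diphenyl(trimethylsilyloxy)methyl]pyrrolidine (20 mol %), PhCO2H (20 mol %), PhMe, 0 °C to rt; (ii) crude lactol, 2,2,6,6-tetramethylpiperidin-1-oxyl (TEMPO, 10 mol %), PhI(OAc)2, CH2Cl2, rt
Reagents that add atoms: none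
Why: Iminium-catalysed Friedel–Crafts alkylation/hemiacetalisation cascade of an electron-rich phenol with an enal, followed by TEMPO/PhI(OAc)2 lactol oxidation; the phenol attacks through either of its two equivalent ortho carbons on the β-face of the E-iminium ion that is not covered by the diphenyl(siloxy)methyl group, which for the (S)-catalyst and an alkyl enal should give the (R)-benzylic center.

Step 2
Reactants: 4 (R)-5,7-dimethoxy-4-pentylchroman-2-one
Product: 6 (R)-5,7-dimethoxy-2-oxo-4-pentylchromane-8-carbaldehyde, via iminium chloride 5 (not isolated)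
Conditions: POCl3, DMF, 0 to 60 °C; then H2O, rt
Reagents that add atoms: N,N-dimethylformamide CN(C)C=O; water O
Why: Vilsmeier–Haack formylation, expected at C8 because this carbon is para to the 5-methoxy and ortho to the 7-methoxy group and is flanked by the tied-back lactone oxygen, whereas C6 lies between two methoxy groups of which the 5-methoxy is forced by the peri C4 substituent to turn its methyl toward C6.

Step 3
Reactants: 6 (R)-5,7-dimethoxy-2-oxo-4-pentylchromane-8-carbaldehyde
Product: 8 (R)-7-hydroxy-5-methoxy-2-oxo-4-pentylchromane-8-carbaldehyde, via aryloxydichloroborane 7 (not isolated)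
Conditions: BCl3 (1.2 equiv), CH2Cl2, −78 to 0 °C; then H2O
Reagents that add atoms: none
Why: Chelation-controlled Lewis acid ether cleavage, in which BCl3 bound to the formyl oxygen reaches only the ortho 7-methoxy group, so that the 5-methoxy group para to the aldehyde should stay.

Step 4
Reactants: 9 2-methylbut-3-en-2-ol; 10 di-tert-butyl dicarbonate
Product: 11 tert-butyl (2-methylbut-3-en-2-yl) carbonate
Conditions: n-BuLi, THF, −78 °C; then Boc2O (10), −78 °C to rt; then H2O
Reagents that add atoms: none
Why: O-Acylation of the lithium alkoxide of a tertiary allylic alcohol by the dicarbonate (mixed carbonate formation).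

Step 5
Reactants: 8 (R)-7-hydroxy-5-methoxy-2-oxo-4-pentylchromane-8-carbaldehyde; 11 tert-butyl (2-methylbut-3-en-2-yl) carbonate
Product: 12 (R)-5-methoxy-7-[(2-methylbut-3-en-2-yl)oxy]-2-oxo-4-pentylchromane-8-carbaldehyde
Conditions: Pd(PPh3)4 (5 mol %), THF, 0 °C
Reagents that add atoms: none
Why: Decarboxylative Tsuji–Trost O-allylation, in which zerovalent palladium ionises the tertiary carbonate, the released tert-butoxide deprotonates the acidic phenol, and under kinetic control at low temperature the phenoxide should attack the more substituted allyl terminus to give the tertiary aryl ether.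

Step 6
Reactants: 12 (R)-5-methoxy-7-[(2-methylbut-3-en-2-yl)oxy]-2-oxo-4-pentylchromane-8-carbaldehyde
Product: 14 (R)-7-hydroxy-5-methoxy-6-(3-methylbut-2-en-1-yl)-2-oxo-4-pentylchromane-8-carbaldehyde, via Claisen dienone 13 (not isolated)
Conditions: PhMe, 110 °C
Reagents that add atoms: none
Why: Aromatic Claisen rearrangement ([3,3]-sigmatropic) of the 1,1-dimethylallyl aryl ether to C6, the only ortho position that carries hydrogen, followed by tautomerisation of the dienone to the phenol, which turns the tertiary ether into the linear prenyl group.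

Step 7
Reactants: 14 (R)-7-hydroxy-5-methoxy-6-(3-methylbut-2-en-1-yl)-2-oxo-4-pentylchromane-8-carbaldehyde; 15 (S)-but-3-en-2-ol
Product: 16 (R)-7-{[(R)-but-3-en-2-yl]oxy}-5-methoxy-6-(3-methylbut-2-en-1-yl)-2-oxo-4-pentylchromane-8-carbaldehyde
Conditions: PPh3, DIAD, THF (1 M), 0 °C to rt
Reagents that add atoms: none
Why: Mitsunobu etherification of the acidic ortho-formyl phenol, in which SN2 displacement of the oxyphosphonium group with inversion should turn the (S)-alcohol into the (R)-aryl ether that becomes C2 of the target.

Step 8
Reactants: 16 (R)-7-{[(R)-but-3-en-2-yl]oxy}-5-methoxy-6-(3-methylbut-2-en-1-yl)-2-oxo-4-pentylchromane-8-carbaldehyde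
Product: 18 (4R,8R,9R)-5-methoxy-8,9-dimethyl-6-(3-methylbut-2-en-1-yl)-4-pentyl-3,4,8,9-tetrahydro-2H,10H-pyrano[2,3-f]chromene-2,10-dione, via carbene enaminol 17 (not isolated)
Conditions: 2-mesityl-6,7-dihydro-5H-pyrrolo[2,1-c][1,2,4]triazol-2-ium chloride (20 mol %), DBU (30 mol %), 1,4-dioxane, 4 Å MS, 80 °C
Reagents that add atoms: none
Why: The triazolylidene formed from the precatalyst and DBU adds to the formyl group of 16 and, after proton transfer, gives enaminol 17, whose former formyl carbon is now nucleophilic (polarity reversal); this carbon bonds to the internal carbon of the O-tethered vinyl group while the enaminol O–H hydrogen passes to the terminal CH2 through a concerted, asynchronous ene-type (Conia-ene-like) transition state, and expulsion of the carbene from the resulting alkoxide gives the ketone. The closest known reaction type is the carbene-catalysed intramolecular hydroacylation of unactivated alkenes that turns 2-(allyloxy)benzaldehydes into chroman-4-ones. The dihydropyranone ring (C10, C10a, C6a, O7, C8, C9) closes in the 6-exo-trig mode, with bond formation at the internal alkene carbon so that the terminal carbon ends as the C9 methyl group. The one new stereocenter, C9, is controlled by the existing (R)-C8: in the half-chair transition state the C8 methyl group should lie pseudo-equatorial and the alkene should be attacked on the face that puts the nascent methyl group trans to it, and because C9 is alpha to the new ketone any cis isomer should converge on the trans-diequatorial (8R,9R) isomer by enolisation under the DBU present. The step needs 6-exo rather than 7-endo closure, secured by the three-atom O–CH tether and the five-centre hydrogen-transfer array; reaction at the vinyl group rather than the prenyl alkene, secured because the prenyl group stands meta to the formyl carbon and cannot reach it; and retention at C8, secured by substoichiometric base and moderate temperature that should not open the new ring by retro-oxa-Michael reaction. The lactone oxygen ortho to the aldehyde raises its electrophilicity toward the carbene, while the lactone carbonyl, being an ester, should be a poor acceptor for the enaminol.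

Step 9
Reactants: 18 (4R,8R,9R)-5-methoxy-8,9-dimethyl-6-(3-methylbut-2-en-1-yl)-4-pentyl-3,4,8,9-tetrahydro-2H,10H-pyrano[2,3-f]chromene-2,10-dione
Product: 20 (R)-3-[(2R,3R)-5-hydroxy-7-methoxy-2,3-dimethyl-8-(3-methylbut-2-en-1-yl)-4-oxochroman-6-yl]octanoic acid, via dilithium salt 19 (not isolated)
Conditions: LiOH (3 equiv), THF/H2O, 0 °C; then 1 M HCl to pH 3–4, 0 °C
Reagents that add atoms: lithium hydroxide [Li+].[OH-]
Why: Saponification of the aryl lactone, after which cold acidification should leave the acid open because the freed phenol is held in a hydrogen bond to the C4 ketone as in the natural chromanone acids; no stereocenter is formed and the trans C2/C3 arrangement is the thermodynamic one, so brief contact with base should not change it.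

**Compound list**

1 | 3,5-dimethoxyphenol | COc1cc(O)cc(OC)c1 | starting material
2 | (E)-oct-2-enal | CCCCC/C=C/C=O | starting material
3 | (4R)-5,7-dimethoxy-4-pentylchroman-2-ol (lactol, anomeric mixture, not isolated) | CCCCC[C@@H]1CC(O)Oc2cc(OC)cc(OC)c12 | intermediate
4 | (R)-5,7-dimethoxy-4-pentylchroman-2-one | CCCCC[C@@H]1CC(=O)Oc2cc(OC)cc(OC)c12 | intermediate
5 | N-{[(4R)-5,7-dimethoxy-2-oxo-4-pentylchroman-8-yl]methylidene}-N-methylmethanaminium chloride (not isolated) | CCCCC[C@@H]1CC(=O)Oc2c(C=[N+](C)C)c(OC)cc(OC)c12.[Cl-] | intermediate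
6 | (R)-5,7-dimethoxy-2-oxo-4-pentylchromane-8-carbaldehyde | CCCCC[C@@H]1CC(=O)Oc2c(C=O)c(OC)cc(OC)c12 | intermediate
7 | (R)-7-[(dichloroboranyl)oxy]-5-methoxy-2-oxo-4-pentylchromane-8-carbaldehyde (not isolated) | CCCCC[C@@H]1CC(=O)Oc2c(C=O)c(OB(Cl)Cl)cc(OC)c12 | intermediate
8 | (R)-7-hydroxy-5-methoxy-2-oxo-4-pentylchromane-8-carbaldehyde | CCCCC[C@@H]1CC(=O)Oc2c(C=O)c(O)cc(OC)c12 | intermediate
9 | 2-methylbut-3-en-2-ol | CC(C)(O)C=C | starting material
10 | di-tert-butyl dicarbonate | CC(C)(C)OC(=O)OC(=O)OC(C)(C)C | starting material
11 | tert-butyl (2-methylbut-3-en-2-yl) carbonate | CC(C)(C)OC(=O)OC(C)(C)C=C | intermediate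
12 | (R)-5-methoxy-7-[(2-methylbut-3-en-2-yl)oxy]-2-oxo-4-pentylchromane-8-carbaldehyde | CCCCC[C@@H]1CC(=O)Oc2c(C=O)c(OC(C)(C)C=C)cc(OC)c12 | intermediate
13 | (4R)-5-methoxy-6-(3-methylbut-2-en-1-yl)-2,7-dioxo-4-pentyl-3,4,6,7-tetrahydro-2H-chromene-8-carbaldehyde (Claisen dienone, not isolated) | CCCCC[C@@H]1CC(=O)OC2=C(C=O)C(=O)C(CC=C(C)C)C(OC)=C12 | intermediate
14 | (R)-7-hydroxy-5-methoxy-6-(3-methylbut-2-en-1-yl)-2-oxo-4-pentylchromane-8-carbaldehyde | CCCCC[C@@H]1CC(=O)Oc2c(C=O)c(O)c(CC=C(C)C)c(OC)c12 | intermediate
15 | (S)-but-3-en-2-ol | C[C@H](O)C=C | starting material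
16 | (R)-7-{[(R)-but-3-en-2-yl]oxy}-5-methoxy-6-(3-methylbut-2-en-1-yl)-2-oxo-4-pentylchromane-8-carbaldehyde | CCCCC[C@@H]1CC(=O)Oc2c(C=O)c(O[C@H](C)C=C)c(CC=C(C)C)c(OC)c12 | intermediate
17 | enaminol adduct of 16 and 2-mesityl-6,7-dihydro-5H-pyrrolo[2,1-c][1,2,4]triazol-3-ylidene (not isolated) | CCCCC[C@@H]1CC(=O)Oc2c(C(O)=C3N(c4c(C)cc(C)cc4C)N=C4CCCN34)c(O[C@H](C)C=C)c(CC=C(C)C)c(OC)c12 | intermediate
18 | (4R,8R,9R)-5-methoxy-8,9-dimethyl-6-(3-methylbut-2-en-1-yl)-4-pentyl-3,4,8,9-tetrahydro-2H,10H-pyrano[2,3-f]chromene-2,10-dione | CCCCC[C@@H]1CC(=O)Oc2c3C(=O)[C@H](C)[C@@H](C)Oc3c(CC=C(C)C)c(OC)c12 | intermediate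
19 | dilithium (R)-3-[(2R,3R)-7-methoxy-2,3-dimethyl-8-(3-methylbut-2-en-1-yl)-5-oxido-4-oxochroman-6-yl]octanoate (not isolated) | CCCCC[C@H](CC(=O)[O-])c1c([O-])c2c(c(CC=C(C)C)c1OC)O[C@H](C)[C@@H](C)C2=O.[Li+].[Li+] | intermediate
20 | (R)-3-[(2R,3R)-5-hydroxy-7-methoxy-2,3-dimethyl-8-(3-methylbut-2-en-1-yl)-4-oxochroman-6-yl]octanoic acid | CCCCC[C@H](CC(=O)O)c1c(O)c2c(c(CC=C(C)C)c1OC)O[C@H](C)[C@@H](C)C2=O | target

**Step count and risks**

Total step count: 9. Longest linear sequence: 8 steps (steps 1, 2, 3, 5, 6, 7, 8, 9, from 3,5-dimethoxyphenol); step 4 is a one-step side branch.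

Steps most likely to fail:

1. Step 8 (key step). What may go wrong: slow addition of the carbene to the doubly ortho-substituted aldehyde, acyl transfer of the enaminol onto the lactone carbonyl, and loss of configuration at C8 by base-induced opening and reclosure of the new ring. The fallback is a radical hydroacylation that sets out from 16 and comes back to the route at 18. With tert-dodecanethiol (30 mol %) and 2,2'-azobis(2-methylpropionitrile) in PhCl at 80 °C, the thiyl radical abstracts the formyl hydrogen (polarity-reversal catalysis). The acyl radical cyclises 6-exo-trig onto the vinyl group and the primary radical takes hydrogen back from the thiol. A catalytic amount of Et3N then equilibrates C9 to the trans isomer. The medium is neutral, so neither the lactone nor C8 should be touched; no new compound is formed on the way (F0).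

2. Step 7. What may go wrong: incomplete etherification of the hindered, hydrogen-bonded phenol, and SN2' attack at the vinyl terminus, which gives the achiral crotyl ether. The fallback sets out from 14 and comes back at 16. Commercial (S)-but-3-yn-2-ol (C[C@H](O)C#C) is converted with MsCl and Et3N in CH2Cl2 at 0 °C into (S)-but-3-yn-2-yl methanesulfonate F1. The caesium phenoxide of 14 (Cs2CO3, DMF, rt) should displace the mesylate with inversion and without allylic transposition to give (R)-7-{[(R)-but-3-yn-2-yl]oxy}-5-methoxy-6-(3-methylbut-2-en-1-yl)-2-oxo-4-pentylchromane-8-carbaldehyde F2. Semihydrogenation of the terminal alkyne (H2, Pd/CaCO3 poisoned with Pb(OAc)2, quinoline, EtOAc) then gives 16.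

3. Step 5. What may go wrong: attack of the phenoxide at the unsubstituted allyl terminus or re-ionisation of the tertiary ether, both leading to the linear O-prenyl ether, and low reactivity of the chelated phenol. The fallback sets out from 8 and comes back at 14, so that steps 4 to 6 are not needed. Bromination at C6, the only free ring position (N-bromosuccinimide, MeCN, 0 °C), gives (R)-6-bromo-7-hydroxy-5-methoxy-2-oxo-4-pentylchromane-8-carbaldehyde F3. Stille coupling with tributyl(3-methylbut-2-en-1-yl)stannane (Pd(PPh3)4, DMF, 90 °C) should then place the linear prenyl group and give 14.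

**Further compounds**

F0 | step 8 | none | none
F1 | step 7 | (S)-but-3-yn-2-yl methanesulfonate | C[C@H](OS(C)(=O)=O)C#C
F2 | step 7 | (R)-7-{[(R)-but-3-yn-2-yl]oxy}-5-methoxy-6-(3-methylbut-2-en-1-yl)-2-oxo-4-pentylchromane-8-carbaldehyde | CCCCC[C@@H]1CC(=O)Oc2c(C=O)c(O[C@H](C)C#C)c(CC=C(C)C)c(OC)c12
F3 | step 5 | (R)-6-bromo-7-hydroxy-5-methoxy-2-oxo-4-pentylchromane-8-carbaldehyde | CCCCC[C@@H]1CC(=O)Oc2c(C=O)c(O)c(Br)c(OC)c12
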